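Bis adduct is the product to count in the beta flask, which is followed here as far as 25.0 min of the asked 50 min, and triple product grows beside it.

| flask | starting material | coupling partner | remark | time |
|---|---|---|---|---|
| beta | 0.85 M | 2.5 M | the very flask that is asked about, followed so far |  |
| gamma | 0.57 M | 2.5 M | run made earlier |  |
| flask | 0.85 M | 2.50 M |  | 50 min |

- beta (time / min: bis adduct / %, triple product / %): 1.50: 8, 5; 5.00: 15, 20; 8.00: 21, 26; 15.0: 32, 33; 20.0: 35, 34; 25.0: 40, 36
- gamma (time / min: bis adduct / %, triple product / %): 3.00: 13, 23; 5.00: 14, 28; 8.00: 21, 38; 12.0: 23, 41; 20.0: 27, 49; 40.0: 37, 53

(standard deviation of a reading: 1.5 percentage points)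

- the analysis behind the earlier runs scatters by 1.5 percentage points, standard deviation

1. equivalents of coupling partner to starting material, everything else as given, that leave most bis adduct at 50 min
2. the amount of bis adduct then, in percent of the starting material charged
3. the amount of bis adduct with the amounts as given

Start with the late beta readings, from 15.0 min to 25.0 min, and divide the gain in bis adduct by the gain in both products, so that time drops out: call this reading the share 0.727, a selectivity averaged over that stretch, but the same ratio reads 0.567 from 5.00 min to 15.0 min, so it drifts and is carried on here as a late reading, not as a constant. At 25.0 min beta still lacks 24.0 % of its charge in either column, so let that remainder arrive in the same share, and bis adduct ends near 57.5 %. But the question has a clock, and the remainder fell from 35.0 % over that stretch, so carry the same ratio on to 50 min, which leaves 9.34 % and gives, by my reckoning, 50.7 % bis adduct. Then look at gamma, which has more partner per starting material and at 20.0 min stands at 49 % triple product against 27 % bis adduct, so look for the best charge below the flask's 2.94 equivalents.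

The forecast gives 50.5 % as charged and 56 % at 2.35 equiv, holding that “Less partner suppresses triple product but slows conversion”.

The flask gives 50.0 % as charged, and 56.3 % at 2.30 equiv.

    starting material + coupling partner → mono adduct (k = 0.0255 M⁻¹ s⁻¹)
    coupling partner + mono adduct → bis adduct (k = 0.00127 M⁻¹ s⁻¹)
    triple product ⇌ isomer of the product (K = 0.178, k = 0.00561 s⁻¹)
    coupling partner + bis adduct ⇌ triple product (K = 1.50 M⁻¹, k = 0.0179 M⁻¹ s⁻¹)

At 50 min this flask still holds 6.79 % mono adduct, the part on its way, beside 6.53 % isomer of the product. Bis adduct stands at 50.0 % in this flask through two reverse steps acting together, triple product back to coupling partner and bis adduct, and isomer of the product back to triple product: the run without the first gives 1.10 %, the run without the second 4.37 %.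

Read the same flask at 3.0 h and the share promises 57.5 %; the computed amount is 56.6 %.

The data are simulated for an exercise; scatter was added.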